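**Strategy**

The route rests on cutting ring A (C1–C5, C10) from ring B at C1–C10 and C4–C5. Ring B, with the C10 angular methyl, the C8 methyl and oxidised C6 and C9 flanking C7=C8, is a masked 2,6-dimethyl-1,4-benzoquinone; the key step exploits this by adding a C1–C4 diene across one quinone alkene. One enantioselective Diels–Alder reaction thus closes ring A, forms both ring-fusion bonds and sets the C4 and C10 quaternary centres with C19 syn to the C10 methyl. The diene is (Z)-2-methylpenta-2,4-dienyl TBS ether, whose Z geometry encodes C4. The C6 carbonyl later corrects C5; the C9 carbonyl anchors the side chain.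

Key step: step 4

Remark (assumption): labdane numbering is used throughout (C19 = CH2O carbon on C4, C18 = C4 methyl, C20 = C10 methyl, C17 = C8 methyl; β = the face carrying C20); the handedness of the boron catalyst in step 4 is assigned from the accepted carbonyl-binding model of this catalyst class, and the mirror-image catalyst, equally available, would be used if the sense of induction proved opposite.

**Route**

Step 1
Reactants: 1 acrolein; 2 ethyl 2-[bis(2,2,2-trifluoroethoxy)phosphoryl]propanoate
Product: 3 ethyl (Z)-2-methylpenta-2,4-dienoate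
Conditions: KN(SiMe3)2, 18-crown-6, THF, −78 °C; aq. NH4Cl
Reagents that add atoms: none
Why: Still–Gennari olefination, in which the electron-poor bis(trifluoroethyl) phosphonate eliminates from the kinetic adduct and should place the ester cis to the vinyl group (Z).

Step 2
Reactants: 3 ethyl (Z)-2-methylpenta-2,4-dienoate
Product: 4 (Z)-2-methylpenta-2,4-dien-1-ol
Conditions: i-Bu2AlH, CH2Cl2, −78 °C; aq. potassium sodium tartrate
Reagents that add atoms: none
Why: 1,2-reduction of the conjugated ester by a dialkylaluminium hydride at low temperature should give the allylic alcohol without touching the diene or its Z geometry.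

Step 3
Reactants: 4 (Z)-2-methylpenta-2,4-dien-1-ol
Product: 5 (Z)-tert-butyldimethyl[(2-methylpenta-2,4-dien-1-yl)oxy]silane
Conditions: TBSCl, imidazole, CH2Cl2, 0 °C → rt
Reagents that add atoms: tert-butyldimethylsilyl chloride, CC(C)(C)[Si](C)(C)Cl
Why: Standard silylation of a primary alcohol; the bulky, weakly basic silyl ether should not compete with the quinone carbonyl for the boron catalyst.

Step 4
Reactants: 5 (Z)-tert-butyldimethyl[(2-methylpenta-2,4-dien-1-yl)oxy]silane; 6 2,6-dimethyl-1,4-benzoquinone
Product: 7 cis-fused adduct (ring A 2-ene; ring B 7-ene-6,9-dione; 4β-CH2OTBS, 10β-methyl, 5β-H)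
Conditions: (R)-1-(2-methylphenyl)-3,3-diphenyltetrahydro-1H,3H-pyrrolo[1,2-c][1,3,2]oxazaborole (20 mol %), Tf2NH (18 mol %), 5 (2 equiv), CH2Cl2, −78 → −20 °C
Reagents that add atoms: none
Why: The reaction is a concerted, asynchronous [4π+2π] cycloaddition in which the cationic boron Lewis acid binds the quinone carbonyl flanked by the two C–H positions (future C6=O), so the methyl-bearing β-carbon (future C10) bonds first to the unsubstituted diene terminus C1 and the hindered terminus C4 then closes onto C5. The closest known reaction type is the oxazaborolidinium-catalysed enantioselective Diels–Alder reaction of 2,6-dialkylbenzoquinones with acyclic dienes. Ring A closes as a cyclohexene by suprafacial–suprafacial addition across one quinone alkene with the quinone carbonyls endo. Three stereocentres form: C10 and C5 share the cis ring fusion imposed by suprafacial addition to the dienophile, C4 follows from the fixed Z geometry (the inside CH2OTBS group ends syn to the C10 methyl and H-5 in the endo mode), and the absolute sense follows from the catalyst shielding one face of the bound enone. The step needs regioselectivity (C1 to C10, C4 to C5), endo selectivity and monoaddition, which are secured by the catalyst-bound carbonyl, by the larger HOMO coefficient at C1 together with the lower hindrance at C5, and by the lower reactivity of the remaining trisubstituted enedione alkene. C4 and C10 persist to the target, whereas C5 is inverted in step 5.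

Step 5
Reactants: 7 cis-fused adduct
Product: 9 trans-fused saturated 6,9-dione (5α-H; 8α-methyl), via cis-fused saturated dione 8 (not isolated)
Conditions: H2 (1 atm), Pd/C, EtOAc, rt; filter; NaOMe (0.2 equiv), MeOH, rt
Reagents that add atoms: none
Why: Heterogeneous catalytic hydrogenation should saturate the ring A C2=C3 bond and the enedione C7=C8 bond, and base-mediated thermodynamic epimerisation then brings C5 (through the C6 enolate) to the trans ring fusion with H-5 α and C8 to the equatorial methyl.

Step 6
Reactants: 9 trans-fused saturated 6,9-dione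
Product: 10 C6 enol triflate (C6(OTf)=C7; C9 ketone intact)
Conditions: LiN(i-Pr)2, THF, −78 °C; PhNTf2, −78 → 0 °C; aq. NH4Cl
Reagents that add atoms: N-phenylbis(trifluoromethanesulfonimide), O=S(=O)(N(c1ccccc1)S(=O)(=O)C(F)(F)F)C(F)(F)F
Why: Kinetic enolate formation and O-triflation: the C7 methylene is the only unhindered acidic position (H-5 and H-8 are tertiary and flanked by quaternary carbons), so the amide base should give the C6–C7 enolate that the triflimide traps on oxygen; no stereocentre is formed.

Step 7
Reactants: 10 C6 enol triflate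
Product: 12 7-en-9-one (C7=C8 conjugated to the C9 ketone; 5α-H), via 6-en-9-one 11 (not isolated)
Conditions: Pd(OAc)2 (5 mol %), PPh3, HCO2H, Bu3N, DMF, 60 °C; then DBU (0.2 equiv), CH2Cl2, rt
Reagents that add atoms: none
Why: Palladium-catalysed formate reduction of the enol triflate (oxidative addition, formate-to-hydride exchange with loss of CO2, reductive elimination) removes the C6 oxygen, and base-mediated isomerisation through the C9 dienolate then moves the alkene into conjugation as C7=C8 without touching C5.

Step 8
Reactants: 12 7-en-9-one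
Product: 13 9-(ethoxyethynyl)-9-hydroxy-7-ene carbinol
Conditions: ethoxyacetylene, n-BuLi, THF, −78 °C; add 12, −78 → 0 °C; aq. NH4Cl
Reagents that add atoms: ethoxyacetylene, C#COCC
Why: 1,2-Addition of a small, linear lithium acetylide to the hindered, non-enolisable C9 carbonyl (alkynylation of a ketone); attack is expected on the α face opposite the C10 methyl, but this centre is erased in step 9.

Step 9
Reactants: 13 9-(ethoxyethynyl)-9-hydroxy-7-ene carbinol
Product: 14 ethyl dienoate (exocyclic C9=C11, C12 = CO2Et, 7-ene)
Conditions: Sc(OTf)3 (5 mol %), CH2Cl2–EtOH, 0 °C → rt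
Reagents that add atoms: none
Why: Meyer–Schuster rearrangement of an alkoxyalkynyl carbinol: Lewis-acid activation of the electron-rich ynol ether, 1,3-oxygen shift and tautomerisation should give the α,β-unsaturated ester, expected mainly with C12 anti to the quaternary C10 (E); either geometry serves step 11.

Step 10
Reactants: 14 ethyl dienoate
Product: 15 dienol (C12 = CH2OH)
Conditions: i-Bu2AlH, CH2Cl2, −78 °C; aq. potassium sodium tartrate
Reagents that add atoms: none
Why: 1,2-Reduction of the conjugated ester with a dialkylaluminium hydride should give the primary allylic alcohol and leave the diene untouched.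

Step 11
Reactants: 15 dienol
Product: 18 9β-vinyl-7-ene (9α-H; 19-OTBS), via sulfonylhydrazine adduct 16 (not isolated), via allylic diazene 17 (not isolated)
Conditions: 2-nitrobenzenesulfonylhydrazide, PPh3, DEAD, N-methylmorpholine, −30 °C → rt
Reagents that add atoms: none
Why: Reductive 1,3-transposition of an allylic alcohol by Mitsunobu displacement at primary C12, loss of sulfinate to the monoalkyl diazene and a retro-ene shift that passes the N–H hydrogen to C9 with loss of N2, forming the C11=C12 vinyl group; delivery on the axial α face, anti to the adjacent C10 methyl, should set C9 with the vinyl group equatorial (β).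

Step 12
Reactants: 18 9β-vinyl-7-ene
Product: 19 C19 alcohol
Conditions: Bu4NF, THF, rt → 40 °C; aq. NH4Cl
Reagents that add atoms: none
Why: Fluoride-mediated cleavage of the silyl ether, driven by the Si–F bond, should free the C19 alcohol while no other group responds.

Step 13
Reactants: 19 C19 alcohol
Product: 20 C19 angelate
Conditions: angelic acid, 2,4,6-trichlorobenzoyl chloride, Et3N, toluene, rt; then 19, 80 °C
Reagents that add atoms: angelic acid, C/C=C(/C)C(=O)O
Why: Yamaguchi-type acylation through the mixed 2,4,6-trichlorobenzoic anhydride without a nucleophilic amine catalyst, conditions under which the (Z)-2-methylbut-2-enoyl group is expected to transfer without isomerisation to the tiglate.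

Step 14
Reactants: 21 but-2-ynoic acid
Product: 22 (Z)-3-iodobut-2-enoic acid
Conditions: NaI, AcOH, 110 °C
Reagents that add atoms: sodium iodide, [Na+].[I-]
Why: Hydroiodination of an ynoic acid by conjugate addition of iodide and anti protonation should give the β-iodo acid with iodine cis to the carboxyl group (Z).

Step 15
Reactants: 22 (Z)-3-iodobut-2-enoic acid
Product: 23 2-(trimethylsilyl)ethyl (Z)-3-iodobut-2-enoate
Conditions: 2-(trimethylsilyl)ethanol, PPh3, DIAD, THF, 0 °C → rt
Reagents that add atoms: 2-(trimethylsilyl)ethanol, C[Si](C)(C)CCO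
Why: Mitsunobu esterification activates the alcohol and not the acyl group, so the β-iodoenoate geometry should not be scrambled by addition–elimination.

Step 16
Reactants: 20 C19 angelate; 23 2-(trimethylsilyl)ethyl (Z)-3-iodobut-2-enoate
Product: 25 2-(trimethylsilyl)ethyl ester of the target, via B-alkyl-9-borabicyclononane 24 (not isolated)
Conditions: 9-BBN, THF, rt; then 23, Pd(dppf)Cl2 (5 mol %), AsPh3, Cs2CO3, DMF–H2O, rt
Reagents that add atoms: none
Why: Anti-Markovnikov hydroboration of the monosubstituted vinyl group by the bulky dialkylborane (trisubstituted alkenes and esters are inert) followed by B-alkyl Suzuki–Miyaura coupling, which proceeds with retention at the vinyl iodide and should therefore fix the 13Z geometry (C12 cis to C15).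

Step 17
Reactants: 25 2-(trimethylsilyl)ethyl ester of the target
Product: 26 (13Z)-19-[(Z)-2-methylbut-2-enoyloxy]labda-7,13-dien-15-oic acid (CNP0249147.1)
Conditions: Bu4NF, THF, 0 °C → rt; dilute aq. HCl
Reagents that add atoms: none
Why: Fluoride-induced β-elimination of the 2-(trimethylsilyl)ethyl ester (loss of fluorotrimethylsilane and ethene) should free the acid under conditions that leave the hindered angelate ester untouched.

**Compound list**

1 | acrolein | C=CC=O | starting material
2 | ethyl 2-[bis(2,2,2-trifluoroethoxy)phosphoryl]propanoate | CCOC(=O)C(C)P(=O)(OCC(F)(F)F)OCC(F)(F)F | starting material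
3 | ethyl (Z)-2-methylpenta-2,4-dienoate | C=C/C=C(/C)C(=O)OCC | intermediate
4 | (Z)-2-methylpenta-2,4-dien-1-ol | C=C/C=C(/C)CO | intermediate
5 | (Z)-tert-butyldimethyl[(2-methylpenta-2,4-dien-1-yl)oxy]silane | C=C/C=C(/C)CO[Si](C)(C)C(C)(C)C | intermediate
6 | 2,6-dimethyl-1,4-benzoquinone | CC1=CC(=O)C=C(C)C1=O | starting material
7 | cis-fused adduct: ring A 2-ene, ring B 7-ene-6,9-dione, 4β-CH2OTBS, 4α-methyl, 10β-methyl, 5β-H | CC(C)(C)[Si](C)(C)OC[C@@]1(C)C=CC[C@]2(C)C(=O)C(C)=CC(=O)[C@H]12 | intermediate
8 | cis-fused saturated 6,9-dione (5β-H; both C8 epimers) | CC(C)(C)[Si](C)(C)OC[C@@]1(C)CCC[C@]2(C)C(=O)C(C)CC(=O)[C@H]12 | intermediate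
9 | trans-fused saturated 6,9-dione (5α-H, 8α-methyl) | CC(C)(C)[Si](C)(C)OC[C@@]1(C)CCC[C@]2(C)C(=O)[C@H](C)CC(=O)[C@@H]12 | intermediate
10 | C6 enol triflate of 9 (C6(OTf)=C7, C9 ketone, 5α-H) | CC(C)(C)[Si](C)(C)OC[C@@]1(C)CCC[C@]2(C)C(=O)[C@H](C)C=C(OS(=O)(=O)C(F)(F)F)[C@@H]12 | intermediate
11 | 6-en-9-one (C6=C7, 8α-methyl, 5α-H) | CC(C)(C)[Si](C)(C)OC[C@@]1(C)CCC[C@]2(C)C(=O)[C@H](C)C=C[C@@H]12 | intermediate
12 | 7-en-9-one (C7=C8 conjugated to C9=O, 5α-H, 19-OTBS) | CC(C)(C)[Si](C)(C)OC[C@@]1(C)CCC[C@]2(C)C(=O)C(C)=CC[C@@H]12 | intermediate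
13 | 9-(ethoxyethynyl)-9-hydroxy-7-ene carbinol (9β-OH epimer expected) | CC(C)(C)[Si](C)(C)OC[C@@]1(C)CCC[C@]2(C)[C@](O)(C#COCC)C(C)=CC[C@@H]12 | intermediate
14 | ethyl (E)-dienoate: exocyclic C9=C11, C12 = CO2Et, 7-ene | CC(C)(C)[Si](C)(C)OC[C@@]1(C)CCC[C@]2(C)/C(=C/C(=O)OCC)C(C)=CC[C@@H]12 | intermediate
15 | (E)-dienol: C12 = CH2OH, exocyclic C9=C11, 7-ene | CC(C)(C)[Si](C)(C)OC[C@@]1(C)CCC[C@]2(C)/C(=C/CO)C(C)=CC[C@@H]12 | intermediate
16 | N-(C12-alkyl)-N-(2-nitrophenylsulfonyl)hydrazine derived from 15 | CC(C)(C)[Si](C)(C)OC[C@@]1(C)CCC[C@]2(C)/C(=C/CN(N)S(=O)(=O)c3ccccc3[N+](=O)[O-])C(C)=CC[C@@H]12 | intermediate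
17 | allylic monoalkyl diazene (C12–N=NH) | CC(C)(C)[Si](C)(C)OC[C@@]1(C)CCC[C@]2(C)/C(=C/CN=N)C(C)=CC[C@@H]12 | intermediate
18 | 9β-vinyl-7-ene (9α-H, 5α-H, 19-OTBS) | CC(C)(C)[Si](C)(C)OC[C@@]1(C)CCC[C@]2(C)[C@@H](C=C)C(C)=CC[C@@H]12 | intermediate
19 | C19 alcohol of 18 | OC[C@@]1(C)CCC[C@]2(C)[C@@H](C=C)C(C)=CC[C@@H]12 | intermediate
20 | C19 angelate [(Z)-2-methylbut-2-enoate] of 19 | C/C=C(/C)C(=O)OC[C@@]1(C)CCC[C@]2(C)[C@@H](C=C)C(C)=CC[C@@H]12 | intermediate
21 | but-2-ynoic acid | CC#CC(=O)O | starting material
22 | (Z)-3-iodobut-2-enoic acid | C/C(I)=C/C(=O)O | intermediate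
23 | 2-(trimethylsilyl)ethyl (Z)-3-iodobut-2-enoate | C/C(I)=C/C(=O)OCC[Si](C)(C)C | intermediate
24 | C12-(9-borabicyclo[3.3.1]nonan-9-yl) derivative of 20 | C/C=C(/C)C(=O)OC[C@@]1(C)CCC[C@]2(C)[C@@H](CCB3C4CCCC3CCC4)C(C)=CC[C@@H]12 | intermediate
25 | 2-(trimethylsilyl)ethyl ester of 26 | C/C=C(/C)C(=O)OC[C@@]1(C)CCC[C@]2(C)[C@@H](CC/C(C)=C\C(=O)OCC[Si](C)(C)C)C(C)=CC[C@@H]12 | intermediate
26 | (13Z)-19-[(Z)-2-methylbut-2-enoyloxy]labda-7,13-dien-15-oic acid (CNP0249147.1) | C/C=C(/C)C(=O)OC[C@@]1(C)CCC[C@]2(C)[C@@H](CC/C(C)=C\C(=O)O)C(C)=CC[C@@H]12 | target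

**Step count and risks**

Total step count: 17. Longest linear sequence: 15 steps (steps 1–13, 16 and 17); steps 14 and 15 prepare coupling partner 23.

Steps most likely to fail:

1. Step 4. The hindered, Z-substituted diene terminus may react too slowly with the catalyst-bound quinone, the diene may isomerise or ionise under the acidic catalyst, and face selection may be eroded. The fallback gives up catalyst control and resolves instead. Setting out from 5 and 6, activation of the same quinone carbonyl with stoichiometric BF3·OEt2 (CH2Cl2, −78 → −20 °C) should give 7 together with its mirror-image adduct F1. Preparative chromatography on a chiral stationary phase (amylose tris(3,5-dimethylphenylcarbamate)) would then separate 7, at which compound the route is rejoined.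

2. Step 5. Epimerisation at C5 may stay incomplete because the cis/trans equilibrium of the ring fusion, with two quaternary neighbours and an angular methyl, may not lie far enough on the trans side. The fallback sets C5 kinetically by dissolving-metal reduction. Setting out from 7, enolisation toward C5 and O-triflation (KN(SiMe3)2, PhNTf2, THF, −78 °C) should give the dienyl triflate F2. Formate reduction (Pd(OAc)2, PPh3, HCO2H, Bu3N, DMF) should give the linear 5,7-dien-9-one F3. Birch-type 1,6-reduction (Li, NH3, t-BuOH, THF, −78 °C; NH4Cl) should protonate C5 on the α face, anti to both axial β substituents C19 and C20, and give the 2,6-dien-9-one F4. DBU then conjugates this to the 2,7-dien-9-one F5, and hydrogenation of the ring A alkene alone (H2, RhCl(PPh3)3, benzene) returns to the route at 12.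

3. Step 11. Hydrogen transfer to C9 in the retro-ene step may show poor facial selectivity, or the Mitsunobu displacement on the dienylic alcohol may be diverted. The fallback replaces the sigmatropic transfer by palladium-mediated hydride delivery. Setting out from 15, formylation (HCO2H, Ac2O, pyridine, 0 °C) should give the allylic formate F6. Heating with Pd(OAc)2 and PBu3 in dioxane should form the π-allylpalladium formate on the less hindered α face, lose CO2 and pass hydride from the metal to the more substituted terminus C9. This leaves the terminal vinyl group and returns to the route at 18.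

Further compounds
F1 | step 4 | mirror-image adduct (enantiomer of 7) | CC(C)(C)[Si](C)(C)OC[C@]1(C)C=CC[C@@]2(C)C(=O)C(C)=CC(=O)[C@@H]12
F2 | step 5 | dienyl triflate (C5=C6(OTf), C7=C8, C9 ketone, ring A 2-ene) | CC(C)(C)[Si](C)(C)OC[C@@]1(C)C=CC[C@]2(C)C(=O)C(C)=CC(OS(=O)(=O)C(F)(F)F)=C12
F3 | step 5 | 2,5,7-trien-9-one (linear 5,7-dien-9-one with ring A 2-ene) | CC(C)(C)[Si](C)(C)OC[C@@]1(C)C=CC[C@]2(C)C(=O)C(C)=CC=C12
F4 | step 5 | 2,6-dien-9-one (5α-H; C8 epimers) | CC(C)(C)[Si](C)(C)OC[C@@]1(C)C=CC[C@]2(C)C(=O)C(C)C=C[C@@H]12
F5 | step 5 | 2,7-dien-9-one (5α-H) | CC(C)(C)[Si](C)(C)OC[C@@]1(C)C=CC[C@]2(C)C(=O)C(C)=CC[C@@H]12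
F6 | step 11 | C12 formate of dienol 15 | CC(C)(C)[Si](C)(C)OC[C@@]1(C)CCC[C@]2(C)/C(=C/COC=O)C(C)=CC[C@@H]12
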